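Target breeds target: one target with substrate and coupling partner gives two, while a slow step without target provides the seed. I wanted to know what stands at the end of each run.

- autumn: substrate 0.20 M; coupling partner 0.220 M; time 25 s
- dusk: substrate 0.20 M; coupling partner 0.220 M; time 50 s

- which of these there is most of at the end, counted by the substrate in it, autumn (substrate / over-reaction product / target)
- which of these there is most of at the end, counted by the substrate in it, dusk (substrate / over-reaction product / target)
- how much there is at the end of the one of these that leads, in percent of the substrate charged: autumn
- how much there is at the end of the one of these that leads, in percent of the substrate charged: dusk

- percent here means substrate units held: one idle adduct counts as two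
- what is said of target includes idle adduct
- in an amount of target, one idle adduct counts as one target
- run time (autumn): 25 s

    substrate + coupling partner + target → 2 target (k1 = 17.0 L² mol⁻² s⁻¹)
    substrate + coupling partner → target (k2 = 1.19 × 10⁻⁴ L mol⁻¹ s⁻¹)
    substrate + target ⇌ idle adduct, settled at all times (K3 = 1.3 L mol⁻¹)
    coupling partner + target → over-reaction product (k4 = 0.0901 L mol⁻¹ s⁻¹)

I treated the fast balance as holding at every moment, so part of target sits as idle adduct. What counts is the free share φ of target, one divided by one plus the balance constant times free substrate, which at the charge is 79.4 %. I held φ there and let substrate and coupling partner fall as target formed. The rate then integrates by hand and puts half of the substrate through at 18.4 s. At that point the half-life of substrate is 4.28 s, and keeping it until 25 s leaves 17.1 % of the substrate in autumn.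

With no over-reaction, autumn's target stands below 82.9 %. From below, I charged over-reaction product with coupling partner at full charge and the substrate wholly target after that half-way point, which costs 13.2 % and leaves target above 69.8 %. I committed to the middle, 76.4 %, with target leading. Dusk allows 7.39 such half-lives. I took its substrate as used and the surplus of coupling partner as over-reaction product, which gives 90.0 %, with target ahead.

The forecast named target for autumn and target for dusk, at 79 % and 87 %, holding that “autocatalysis, somewhat damped by the idle adduct, then takes off”. Its autumn value lies inside my bracket and above my middle, and its dusk value lies below mine.

The simulation puts target ahead in autumn at 73.8 %, which is inside the bracket, and target ahead in dusk at 85.7 %.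

In dusk, the making of target had 1.5 % of its turnover behind it at 10.0 s, and it ran at a substrate half-life of 4.1 s at 18.5 s, against my 4.28 s. The loss to over-reaction product in dusk had 50 % of its turnover behind it at 25.0 s and continued while 5.64 % of the coupling partner remained at the end. At autumn's end, with 18 % of the substrate free, φ had risen to 95.5 %. In the neighbour charged with 0.50 M of substrate, φ at the end is 76.7 %, and substrate leads at 46.7 % against target's 42.7 %.

The numbers of this flask come from no measurement.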